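**Retrosynthetic overview**
1. Target 22 ⇐ 14-deoxy 1(10)-E germacranolide 21, by a last allylic hydroxylation of C14 (SeO2) that also turns the ring olefin from E to the required ring-cis geometry.
2. 21 ⇐ ten-membered hydroxy ester 18, by O8-methacrylation, then desilylation and 6,12-lactonisation (lactone ring formed second).
3. 18 ⇐ seco aldehyde/allyl bromide 15, by an electrochemical, Cr-catalytic macrocyclic allylation forming C7–C8 (ten-membered ring formed first; sets C7 and C8).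
4. 15 ⇐ lactone 7 (reduction, Baylis–Hillman homologation at C7) ⇐ bought (R)-lactone 5 + iodide 4 (trans-alkylation sets C4 from C6).
5. 4 ⇐ alkyne 1, by Zr-catalysed carboalumination and oxirane opening (E-trisubstituted olefin).

Assumption and convention: lactone 5 (sold, made from D-glutamic acid) and alkyne 1 are taken as purchasable; C1–C15 are germacranolide labels (C6/C7 lactone carbons, C8 ester carbon, C4 the CH–CH2OH carbon, C1=C10 ring olefin, C14/C15 the CH2OH carbons, C11–C13 the α-methylene acyl unit).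

**Step 1**
Reactants: 1 1-[(but-3-yn-1-yloxy)methyl]-4-methoxybenzene
Product: 3 (3E)-6-[(4-methoxybenzyl)oxy]-4-methylhex-3-en-1-ol, via alkenyldimethylalane 2 (not isolated)
Conditions: Me3Al (2.5 eq), Cp2ZrCl2 (0.25 eq), CH2Cl2, 0 °C → rt; evaporate, THF, n-BuLi, −78 °C; oxirane, −78 → 0 °C; aq. Rochelle salt
Reagents that add atoms: trimethylaluminium C[Al](C)C; oxirane C1CO1
Why: Negishi Zr-catalysed carboalumination adds Me–Al syn and regioselectively across the terminal alkyne and the derived alkenylalanate opens oxirane with retention, so the E-trisubstituted olefin (C14 methyl cis to C2) is fixed.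

**Step 2**
Reactants: 3 (3E)-6-[(4-methoxybenzyl)oxy]-4-methylhex-3-en-1-ol
Product: 4 1-({[(3E)-6-iodo-3-methylhex-3-en-1-yl]oxy}methyl)-4-methoxybenzene
Conditions: I2, PPh3, imidazole, CH2Cl2, 0 °C
Reagents that add atoms: iodine II
Why: Appel-type iodination of the primary alcohol via the alkoxyphosphonium salt, which leaves the olefin untouched.

**Step 3**
Reactants: 5 (5R)-5-[(trityloxy)methyl]oxolan-2-one; 4 1-({[(3E)-6-iodo-3-methylhex-3-en-1-yl]oxy}methyl)-4-methoxybenzene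
Product: 7 (3S,5R)-3-[(3E)-6-[(4-methoxybenzyl)oxy]-4-methylhex-3-en-1-yl]-5-[(trityloxy)methyl]oxolan-2-one, via lithium enolate 6 (not isolated)
Conditions: LDA, THF, −78 °C; then 4, DMPU, −78 → −30 °C
Reagents that add atoms: none
Why: SN2 alkylation of the lactone lithium enolate occurs on the face anti to the bulky CH2OTr group, giving the 3,5-trans lactone, so C4 (S) is set by the bought C6 centre (1,3-induction).

**Step 4**
Reactants: 7 (3S,5R)-3-[(3E)-6-[(4-methoxybenzyl)oxy]-4-methylhex-3-en-1-yl]-5-[(trityloxy)methyl]oxolan-2-one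
Product: 8 (2S,4R)-2-[(3E)-6-[(4-methoxybenzyl)oxy]-4-methylhex-3-en-1-yl]-5-(trityloxy)pentane-1,4-diol
Conditions: LiAlH4, THF, 0 °C
Reagents that add atoms: none
Why: Hydride reduction of the lactone gives the C15/C6 diol without touching a stereocentre, the olefin or the ethers.

**Step 5**
Reactants: 8 (2S,4R)-2-[(3E)-6-[(4-methoxybenzyl)oxy]-4-methylhex-3-en-1-yl]-5-(trityloxy)pentane-1,4-diol
Product: 9 (2S,4R)-1,4-bis[(tert-butyldimethylsilyl)oxy]-2-[(3E)-6-[(4-methoxybenzyl)oxy]-4-methylhex-3-en-1-yl]-5-(trityloxy)pentane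
Conditions: TBSOTf (2.4 eq), 2,6-lutidine, CH2Cl2, −78 → 0 °C
Reagents that add atoms: tert-butyldimethylsilyl trifluoromethanesulfonate CC(C)(C)[Si](C)(C)OS(=O)(=O)C(F)(F)F
Why: Silyl triflate silylation protects both O15 and O6 in one operation, and a silyloxy group at C6 is a poor leaving group for the later allylmetal.

**Step 6**
Reactants: 9 (2S,4R)-1,4-bis[(tert-butyldimethylsilyl)oxy]-2-[(3E)-6-[(4-methoxybenzyl)oxy]-4-methylhex-3-en-1-yl]-5-(trityloxy)pentane
Product: 10 (2R,4S)-2,5-bis[(tert-butyldimethylsilyl)oxy]-4-[(3E)-6-[(4-methoxybenzyl)oxy]-4-methylhex-3-en-1-yl]pentan-1-ol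
Conditions: HCO2H/Et2O (1:1), rt, 15 min; aq. NaHCO3
Reagents that add atoms: none
Why: SN1 acidolysis of the trityl ether is much faster than cleavage of TBS or PMB ethers under brief formic acid treatment.

**Step 7**
Reactants: 10 (2R,4S)-2,5-bis[(tert-butyldimethylsilyl)oxy]-4-[(3E)-6-[(4-methoxybenzyl)oxy]-4-methylhex-3-en-1-yl]pentan-1-ol
Product: 11 (2R,4S)-2,5-bis[(tert-butyldimethylsilyl)oxy]-4-[(3E)-6-[(4-methoxybenzyl)oxy]-4-methylhex-3-en-1-yl]pentanal
Conditions: Dess–Martin periodinane, NaHCO3, CH2Cl2, 0 °C → rt; used crude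
Reagents that add atoms: none
Why: Buffered Dess–Martin oxidation gives the α-silyloxy aldehyde (C7) under non-basic conditions that do not epimerise C6.

**Step 8**
Reactants: 11 (2R,4S)-2,5-bis[(tert-butyldimethylsilyl)oxy]-4-[(3E)-6-[(4-methoxybenzyl)oxy]-4-methylhex-3-en-1-yl]pentanal
Product: 12 tert-butyl (4R,6S)-4,7-bis[(tert-butyldimethylsilyl)oxy]-3-hydroxy-6-[(3E)-6-[(4-methoxybenzyl)oxy]-4-methylhex-3-en-1-yl]-2-methylideneheptanoate (both C3 epimers)
Conditions: tert-butyl acrylate (5 eq), DABCO (1 eq), MeOH (few eq), rt, 4–6 d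
Reagents that add atoms: tert-butyl acrylate C=CC(=O)OC(C)(C)C
Why: Morita–Baylis–Hillman reaction of an activated α-oxygenated aldehyde installs C11–C13; the new carbinol centre is erased in step 9, and the tert-butyl ester later blocks lactonisation of O8 onto C12.

**Step 9**
Reactants: 12 tert-butyl (4R,6S)-4,7-bis[(tert-butyldimethylsilyl)oxy]-3-hydroxy-6-[(3E)-6-[(4-methoxybenzyl)oxy]-4-methylhex-3-en-1-yl]-2-methylideneheptanoate
Product: 13 tert-butyl (2Z,4R,6S)-2-(bromomethyl)-4,7-bis[(tert-butyldimethylsilyl)oxy]-6-[(3E)-6-[(4-methoxybenzyl)oxy]-4-methylhex-3-en-1-yl]hept-2-enoate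
Conditions: NBS, Me2S, CH2Cl2, 0 °C → rt
Reagents that add atoms: N-bromosuccinimide O=C1CCC(=O)N1Br
Why: Corey–Kim-type activation and SN2′ attack of bromide on the Baylis–Hillman alcohol give the thermodynamically preferred (Z)-2-(bromomethyl)enoate (C6 trans to the ester).

**Step 10**
Reactants: 13 tert-butyl (2Z,4R,6S)-2-(bromomethyl)-4,7-bis[(tert-butyldimethylsilyl)oxy]-6-[(3E)-6-[(4-methoxybenzyl)oxy]-4-methylhex-3-en-1-yl]hept-2-enoate
Product: 14 tert-butyl (2Z,4R,6S)-2-(bromomethyl)-4,7-bis[(tert-butyldimethylsilyl)oxy]-6-[(3E)-6-hydroxy-4-methylhex-3-en-1-yl]hept-2-enoate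
Conditions: DDQ, CH2Cl2/pH 7 buffer, 0 °C
Reagents that add atoms: none
Why: Oxidative PMB ether cleavage by DDQ frees O8 and leaves the silyl ethers, the allylic bromide and both olefins intact.

**Step 11**
Reactants: 14 tert-butyl (2Z,4R,6S)-2-(bromomethyl)-4,7-bis[(tert-butyldimethylsilyl)oxy]-6-[(3E)-6-hydroxy-4-methylhex-3-en-1-yl]hept-2-enoate
Product: 15 tert-butyl (2Z,4R,6S)-2-(bromomethyl)-4,7-bis[(tert-butyldimethylsilyl)oxy]-6-[(3E)-4-methyl-6-oxohex-3-en-1-yl]hept-2-enoate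
Conditions: Dess–Martin periodinane, NaHCO3, CH2Cl2, 0 °C, 30 min; filtered through Florisil and used at once
Reagents that add atoms: none
Why: Buffered Dess–Martin oxidation is the standard way to a β,γ-unsaturated aldehyde (C8) without migration of the olefin into conjugation.

**Step 12**
Reactants: 15 tert-butyl (2Z,4R,6S)-2-(bromomethyl)-4,7-bis[(tert-butyldimethylsilyl)oxy]-6-[(3E)-4-methyl-6-oxohex-3-en-1-yl]hept-2-enoate
Product: 18 tert-butyl 2-[(1R,2R,4E,8S,10R)-10-[(tert-butyldimethylsilyl)oxy]-8-{[(tert-butyldimethylsilyl)oxy]methyl}-2-hydroxy-4-methylcyclodec-4-en-1-yl]prop-2-enoate, via allylchromium species 16 (not isolated), via trimethylsilyl ether 17 (not isolated)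
Conditions: CrCl3·3THF (15 mol%), Me3SiCl (3 eq), LiCl, Bu4NPF6, DMF/THF, undivided cell, Al anode/Ni-foam cathode, 2 mA (ca. 2.2 F/mol, cathode near −1.0 V vs Ag/AgCl), 15 added over 10 h (final 2 mM), rt; then 1 M HCl, THF, 0 °C
Reagents that add atoms: none
Why: Proposed new method: a cathodically driven, chromium-catalytic macrocyclic Nozaki–Hiyama (Barbier-type) carbonyl allylation, in which Cr(III) is reduced at the cathode to Cr(II), two Cr(II) turn the allylic bromide into the (Z)-2-(alkoxycarbonyl)allylchromium(III) 16 at very low steady-state concentration, 16 adds to the tethered aldehyde through a chair Zimmerman–Traxler transition state (C6 pseudo-axial, C9 equatorial, giving the 7,8-syn relation that Baylis–Hillman bromides normally give) on the olefin face anti to the C6 silyloxy group with H6 eclipsing the olefin (A1,3 strain), so that C7 (S) and C8 (R) follow from the bought C6 centre, and Me3SiCl cleaves the Cr–O bond so that Cr(III) returns to the cathode and the alkoxide cannot attack C12; the closest known reactions are the stoichiometric CrCl2-mediated macrocyclic allylation used to close germacranolide rings and the intermolecular Cr-catalytic (Mn/Me3SiCl or electrochemical) Nozaki–Hiyama–Kishi couplings.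

**Step 13**
Reactants: 18 tert-butyl 2-[(1R,2R,4E,8S,10R)-10-[(tert-butyldimethylsilyl)oxy]-8-{[(tert-butyldimethylsilyl)oxy]methyl}-2-hydroxy-4-methylcyclodec-4-en-1-yl]prop-2-enoate
Product: 19 (1R,2R,4E,8S,10R)-1-[3-(tert-butoxy)-3-oxoprop-1-en-2-yl]-10-[(tert-butyldimethylsilyl)oxy]-8-{[(tert-butyldimethylsilyl)oxy]methyl}-4-methylcyclodec-4-en-2-yl 2-methylprop-2-enoate
Conditions: methacrylic anhydride, Et3N, DMAP (cat.), BHT, CH2Cl2, 0 °C → rt
Reagents that add atoms: methacrylic anhydride CC(=C)C(=O)OC(=O)C(C)=C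
Why: DMAP-catalysed acylation of the only free hydroxyl (O8) proceeds with retention at C8.

**Step 14**
Reactants: 19 (1R,2R,4E,8S,10R)-1-[3-(tert-butoxy)-3-oxoprop-1-en-2-yl]-10-[(tert-butyldimethylsilyl)oxy]-8-{[(tert-butyldimethylsilyl)oxy]methyl}-4-methylcyclodec-4-en-2-yl 2-methylprop-2-enoate
Product: 21 (3aS,4R,6E,10S,11aR)-10-(hydroxymethyl)-6-methyl-3-methylidene-2-oxo-2,3,3a,4,5,8,9,10,11,11a-decahydrocyclodeca[b]furan-4-yl 2-methylprop-2-enoate, via diol tert-butyl ester 20 (not isolated)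
Conditions: HF·pyridine, pyridine/THF, 0 °C → rt; then TFA/CH2Cl2 (1:9), 0 °C
Reagents that add atoms: none
Why: Fluoride desilylation frees O6 and O15, and acid-promoted lactonisation of O6 onto the tert-butyl ester (loss of isobutene) gives the trans-fused α-methylene-γ-butyrolactone because C6 and C7 are already set and O8 is acylated.

**Step 15**
Reactants: 21 (3aS,4R,6E,10S,11aR)-10-(hydroxymethyl)-6-methyl-3-methylidene-2-oxo-2,3,3a,4,5,8,9,10,11,11a-decahydrocyclodeca[b]furan-4-yl 2-methylprop-2-enoate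
Product: 22 (3aS,4R,6E,10S,11aR)-6,10-bis(hydroxymethyl)-3-methylidene-2-oxo-2,3,3a,4,5,8,9,10,11,11a-decahydrocyclodeca[b]furan-4-yl 2-methylprop-2-enoate
Conditions: SeO2 (0.5 eq), t-BuOOH (3 eq), CH2Cl2, rt
Reagents that add atoms: tert-butyl hydroperoxide CC(C)(C)OO
Why: Riley–Sharpless allylic oxidation (ene reaction, then [2,3]-sigmatropic shift) hydroxylates the C14 methyl and, because the [2,3] step places CH2OH trans to C2, turns the 1(10)-E olefin into the ring-cis geometry, as is known for 1(10)-E germacranolides, while the electron-poor acrylate units do not react.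

**Compound list**
1 | 1-[(but-3-yn-1-yloxy)methyl]-4-methoxybenzene | C#CCCOCc1ccc(OC)cc1 | starting material
2 | [(1E)-4-[(4-methoxybenzyl)oxy]-2-methylbut-1-en-1-yl]dimethylalumane | C[Al](C)/C=C(\C)CCOCc1ccc(OC)cc1 | intermediate
3 | (3E)-6-[(4-methoxybenzyl)oxy]-4-methylhex-3-en-1-ol | OCC/C=C(\C)CCOCc1ccc(OC)cc1 | intermediate
4 | 1-({[(3E)-6-iodo-3-methylhex-3-en-1-yl]oxy}methyl)-4-methoxybenzene | ICC/C=C(\C)CCOCc1ccc(OC)cc1 | intermediate
5 | (5R)-5-[(trityloxy)methyl]oxolan-2-one | O=C1CC[C@H](COC(c2ccccc2)(c2ccccc2)c2ccccc2)O1 | starting material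
6 | lithium enolate of 5 | [Li+].[O-]C1=CC[C@H](COC(c2ccccc2)(c2ccccc2)c2ccccc2)O1 | intermediate
7 | (3S,5R)-3-[(3E)-6-[(4-methoxybenzyl)oxy]-4-methylhex-3-en-1-yl]-5-[(trityloxy)methyl]oxolan-2-one | COc1ccc(COCC/C(C)=C/CC[C@H]2C[C@H](COC(c3ccccc3)(c3ccccc3)c3ccccc3)OC2=O)cc1 | intermediate
8 | (2S,4R)-2-[(3E)-6-[(4-methoxybenzyl)oxy]-4-methylhex-3-en-1-yl]-5-(trityloxy)pentane-1,4-diol | COc1ccc(COCC/C(C)=C/CC[C@H](CO)C[C@@H](O)COC(c2ccccc2)(c2ccccc2)c2ccccc2)cc1 | intermediate
9 | (2S,4R)-1,4-bis[(tert-butyldimethylsilyl)oxy]-2-[(3E)-6-[(4-methoxybenzyl)oxy]-4-methylhex-3-en-1-yl]-5-(trityloxy)pentane | COc1ccc(COCC/C(C)=C/CC[C@H](CO[Si](C)(C)C(C)(C)C)C[C@@H](O[Si](C)(C)C(C)(C)C)COC(c2ccccc2)(c2ccccc2)c2ccccc2)cc1 | intermediate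
10 | (2R,4S)-2,5-bis[(tert-butyldimethylsilyl)oxy]-4-[(3E)-6-[(4-methoxybenzyl)oxy]-4-methylhex-3-en-1-yl]pentan-1-ol | COc1ccc(COCC/C(C)=C/CC[C@H](CO[Si](C)(C)C(C)(C)C)C[C@@H](O[Si](C)(C)C(C)(C)C)CO)cc1 | intermediate
11 | (2R,4S)-2,5-bis[(tert-butyldimethylsilyl)oxy]-4-[(3E)-6-[(4-methoxybenzyl)oxy]-4-methylhex-3-en-1-yl]pentanal | COc1ccc(COCC/C(C)=C/CC[C@H](CO[Si](C)(C)C(C)(C)C)C[C@@H](O[Si](C)(C)C(C)(C)C)C=O)cc1 | intermediate
12 | tert-butyl (4R,6S)-4,7-bis[(tert-butyldimethylsilyl)oxy]-3-hydroxy-6-[(3E)-6-[(4-methoxybenzyl)oxy]-4-methylhex-3-en-1-yl]-2-methylideneheptanoate (C3 epimers) | COc1ccc(COCC/C(C)=C/CC[C@H](CO[Si](C)(C)C(C)(C)C)C[C@@H](O[Si](C)(C)C(C)(C)C)C(O)C(=C)C(=O)OC(C)(C)C)cc1 | intermediate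
13 | tert-butyl (2Z,4R,6S)-2-(bromomethyl)-4,7-bis[(tert-butyldimethylsilyl)oxy]-6-[(3E)-6-[(4-methoxybenzyl)oxy]-4-methylhex-3-en-1-yl]hept-2-enoate | COc1ccc(COCC/C(C)=C/CC[C@H](CO[Si](C)(C)C(C)(C)C)C[C@@H](O[Si](C)(C)C(C)(C)C)/C=C(\CBr)C(=O)OC(C)(C)C)cc1 | intermediate
14 | tert-butyl (2Z,4R,6S)-2-(bromomethyl)-4,7-bis[(tert-butyldimethylsilyl)oxy]-6-[(3E)-6-hydroxy-4-methylhex-3-en-1-yl]hept-2-enoate | OCC/C(C)=C/CC[C@H](CO[Si](C)(C)C(C)(C)C)C[C@@H](O[Si](C)(C)C(C)(C)C)/C=C(\CBr)C(=O)OC(C)(C)C | intermediate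
15 | tert-butyl (2Z,4R,6S)-2-(bromomethyl)-4,7-bis[(tert-butyldimethylsilyl)oxy]-6-[(3E)-4-methyl-6-oxohex-3-en-1-yl]hept-2-enoate | O=CC/C(C)=C/CC[C@H](CO[Si](C)(C)C(C)(C)C)C[C@@H](O[Si](C)(C)C(C)(C)C)/C=C(\CBr)C(=O)OC(C)(C)C | intermediate
16 | allyl(dichloro)chromium(III) species derived from 15 (CH2Br replaced by CH2CrCl2) | O=CC/C(C)=C/CC[C@H](CO[Si](C)(C)C(C)(C)C)C[C@@H](O[Si](C)(C)C(C)(C)C)/C=C(\C[Cr](Cl)Cl)C(=O)OC(C)(C)C | intermediate
17 | O8-trimethylsilyl ether of 18 | C[Si](C)(C)O[C@@H]1C/C(C)=C/CC[C@H](CO[Si](C)(C)C(C)(C)C)C[C@@H](O[Si](C)(C)C(C)(C)C)[C@@H]1C(=C)C(=O)OC(C)(C)C | intermediate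
18 | tert-butyl 2-[(1R,2R,4E,8S,10R)-10-[(tert-butyldimethylsilyl)oxy]-8-{[(tert-butyldimethylsilyl)oxy]methyl}-2-hydroxy-4-methylcyclodec-4-en-1-yl]prop-2-enoate | O[C@@H]1C/C(C)=C/CC[C@H](CO[Si](C)(C)C(C)(C)C)C[C@@H](O[Si](C)(C)C(C)(C)C)[C@@H]1C(=C)C(=O)OC(C)(C)C | intermediate
19 | (1R,2R,4E,8S,10R)-1-[3-(tert-butoxy)-3-oxoprop-1-en-2-yl]-10-[(tert-butyldimethylsilyl)oxy]-8-{[(tert-butyldimethylsilyl)oxy]methyl}-4-methylcyclodec-4-en-2-yl 2-methylprop-2-enoate | C=C(C)C(=O)O[C@@H]1C/C(C)=C/CC[C@H](CO[Si](C)(C)C(C)(C)C)C[C@@H](O[Si](C)(C)C(C)(C)C)[C@@H]1C(=C)C(=O)OC(C)(C)C | intermediate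
20 | desilylated diol tert-butyl ester of 19 (free O6–H and O15–H) | C=C(C)C(=O)O[C@@H]1C/C(C)=C/CC[C@H](CO)C[C@@H](O)[C@@H]1C(=C)C(=O)OC(C)(C)C | intermediate
21 | (3aS,4R,6E,10S,11aR)-10-(hydroxymethyl)-6-methyl-3-methylidene-2-oxo-2,3,3a,4,5,8,9,10,11,11a-decahydrocyclodeca[b]furan-4-yl 2-methylprop-2-enoate | C=C(C)C(=O)O[C@@H]1C/C(C)=C/CC[C@H](CO)C[C@H]2OC(=O)C(=C)[C@H]12 | intermediate
22 | (3aS,4R,6E,10S,11aR)-6,10-bis(hydroxymethyl)-3-methylidene-2-oxo-2,3,3a,4,5,8,9,10,11,11a-decahydrocyclodeca[b]furan-4-yl 2-methylprop-2-enoate | C=C(C)C(=O)O[C@@H]1C/C(CO)=C\CC[C@H](CO)C[C@H]2OC(=O)C(=C)[C@H]12 | target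

**Step count and risks**
Total step count: 15. Longest linear sequence: 15 steps (1 → 22; lactone 5 is bought and enters at step 3).

Step 12, the new electrochemical macrocyclisation, is the most likely to fail. The allylic bromide may be reduced directly at the cathode, the seco compound may oligomerise, or the ring may close with another C7/C8 configuration than the transition-state model predicts. The fallback sets out from 15 and comes back at 18. It drops electrolysis and uses the known stoichiometric chromium(II) chloride-mediated intramolecular Nozaki–Hiyama allylation (CrCl2, 8 eq, THF/DMF, rt, syringe-pump addition to about 1 mM, dilute HCl work-up), the reaction by which germacranolide ten-membered rings have been closed. The tert-butyl ester still keeps the chromium alkoxide from lactonising, and this fallback makes no compound outside the list (F0).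

Step 15, the selenium dioxide oxidation, is second. It could attack the C9 or C2 methylene instead of C14, over-oxidise to the enal, or leave the olefin geometry mixed. The fallback sets out from 21 and comes back at 22. Schenck ene photo-oxygenation (O2, tetraphenylporphyrin, visible light, CH2Cl2, −20 °C) moves the olefin to the exocyclic C10=C14 position and gives the C1 allylic hydroperoxide F1. Triphenylphosphine reduces it to the C1 allylic alcohol F2. A catalytic oxorhenium 1,3-allylic transposition (Ph3SiOReO3, Et2O, 0 °C) then moves the hydroxyl to C14 and the olefin back to C1=C10, giving the thermodynamically preferred primary allylic alcohol 22.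

Step 8, the Baylis–Hillman reaction, is third. tert-Butyl acrylate is a sluggish partner, and days of exposure to DABCO may epimerise C6 or move the silyl group. The fallback sets out from 11 and comes back at 12. It replaces amine catalysis by a stoichiometric vinylalumination: tert-butyl propiolate is hydroaluminated with DIBAL-H/N-methylmorpholine N-oxide (THF, 0 °C) to the α-aluminoacrylate [1-(tert-butoxycarbonyl)ethenyl]diisobutylalane F3, which adds to aldehyde 11 within minutes at 0 °C and gives 12 after Rochelle-salt work-up.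

**Further compounds**
F0 | step 12 | none | none
F1 | step 15 | C1 allylic hydroperoxide of 21 with exocyclic C10=C14 olefin (C1 epimers) | C=C(C)C(=O)O[C@@H]1CC(=C)C(OO)CC[C@H](CO)C[C@H]2OC(=O)C(=C)[C@H]12
F2 | step 15 | C1 allylic alcohol of 21 with exocyclic C10=C14 olefin (C1 epimers) | C=C(C)C(=O)O[C@@H]1CC(=C)C(O)CC[C@H](CO)C[C@H]2OC(=O)C(=C)[C@H]12
F3 | step 8 | [1-(tert-butoxycarbonyl)ethenyl]diisobutylalane | C=C([Al](CC(C)C)CC(C)C)C(=O)OC(C)(C)C
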